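Over a run of 80 min, I want to know how far this charge of solid substrate gets and what stands in the flask at the end.

    crystals ⇌ product, rate k1*(cs1 - [product]) while solid is left; crystals form when [product] > cs1 (cs1 = 2.8 mM, k1 = 0.154 s⁻¹)
    starting material + starting material ⇌ product (K2 = 61 M⁻¹, k2 = 0.507 M⁻¹ s⁻¹)
    solid substrate ⇌ starting material, rate k3*(cs3 - [starting material]) while solid is left; crystals form when [starting material] > cs3 (cs3 = 0.20 M, k3 = 0.00809 s⁻¹)

solid substrate 0.22 M; time 80 min

- a species is counted by the solid substrate in it: one product or crystals counts as two
- amounts and yields of product count crystals too
- where a step has two of a species, its rate is k times that concentration squared, and two are used at each turn
- given per volume of solution although it is solid: solid substrate, crystals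
- at the start none of the solid substrate is in solution
- what has only dissolved of solid substrate counts as not reacted
- the reaction counts as stopped when no species that holds the solid substrate changes by six tenths of a point or more over the second half of the time
- run time (flask): 80 min

- which holds at 80 min: what has brought the reaction to rest, or that it has not come to rest (for what has run out or reacted, a solid counts together with what of it has only dissolved) (forward and back rates have come level / all of the solid substrate has reacted / it is still moving)
- part of the solid substrate that has turned into other species by 80 min (what has only dissolved does not count)
- amount of product at 80 min, in percent of the solid substrate charged
- amount of product if the flask were left three thousand times as long, in percent of the solid substrate charged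

The charge sits in four forms: solid substrate, starting material, and product and crystals, which count two each. Once crystals stand and the supply from the solid has stopped, [product] comes to rest at 2.8 mM. When pairing runs level both ways, [starting material] is then the square root of 2.8 mM over 61 M⁻¹, 6.78 mM; I call this the rest level. It is far less than the solubility 0.20 M, so at rest the solution stands short of saturation, and I expect the solid to dissolve completely. The balance then leaves the charge less the rest level as product, counting crystals: 96.9 %. The conversion is the same, 96.9 %.

| Rung | Time | The flask after it |
|---|---|---|
| crystals follow [product] | 0.108 min | [product] follows its supply |
| pairing relaxes near rest | 0.524 min | [starting material] follows the solid's supply |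
| solid dissolves, at least | 2.27 min | no solid substrate |
| the run | 80 min | at rest |

Each rung is shorter than the next, and the solid's time is far shorter than the run. So I expect forward and back rates have come level, and waiting longer leaves 96.9 %.

The forecast gives forward and back rates have come level, with 96.9 % conversion, 96.9 % product and 96.9 % in the long run: "the flask is long since at equilibrium and waiting longer changes nothing". It reckons as I do, so our agreement checks nothing.

The simulation gives forward and back rates have come level, with 96.9 % conversion, 96.9 % product and 96.9 % in the long run.

In this flask the pairing half-life of 0.524 min is short against the 80 min run, and starting material stands at 3.08 % of the charge, the rest level's share 3.08 %. Going down in charge, the simulated product yield has moved by 5 points at 0.0839 M of solid substrate.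

For the flask charged with 0.055 M, the rest level gives 87.7 % product. The computed result is 87.7 %.

The numbers were chosen freely.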